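You asked which set-up keeps target best, and you guessed the dosed flask; here is the quick reckoning.

| flask | substrate | enzyme | time | remark |
|---|---|---|---|---|
| south-east | 0.15 M (fed, over 10.0 h) | 0.15 mM | 10 h | a stirred flask in which substrate is dosed at a steady rate over 10.0 h without added volume, worked up at 10 h |
| east | 0.15 M | 0.15 mM |  | one stirred flow tank at steady state, fed with the mixture as stated, mean residence time 30.0 h |
| west | 0.15 M | 0.15 mM | 10 h | everything together in a closed stirred flask, run for 10 h |
| south-west | 0.15 M | 0.15 mM |  | a single well-mixed tank run continuously and read at steady state, 10 h in it on average |

    substrate + enzyme ⇌ complex (K1 = 30.4 M⁻¹, k1 = 4.12 × 10⁵ M⁻¹ h⁻¹)
    complex → enzyme + target (k2 = 471 h⁻¹)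
    target → over-reaction product (k3 = 0.0610 h⁻¹)

- the set-up with the highest share of target in all that became target or over-reaction product, at the outlet or at the end ("none" if the first two lie within 2 percentage points) (south-east / east / west / south-west / none)
- share of target in all that became target or over-reaction product, at the outlet or at the end, south-east
- share of target in all that became target or over-reaction product, at the outlet or at the end, east
- share of target in all that became target or over-reaction product, at the outlet or at the end, west
- share of target in all that became target or over-reaction product, at the outlet or at the end, south-west

- the stated concentrations are those of everything mixed, before any reaction; amounts are the same in each set-up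
- the feed brings no volume worth counting
- run time (south-east): 10 h

I would carry the clearing time, 2.12 h: the substrate charge divided by the enzyme's top rate, the turnover constant times c(enzyme). That top rate is 0.0707 M h⁻¹.

The clearing time marks the crossing. In south-east the dose takes 10.0 h, longer than the clearing time, so the feed is the rate-limiting step. I take target in south-east as appearing evenly, which makes it on average 5.00 h old at the end. In west, reckoned at the top rate throughout, target appears over the first 2.12 h, which puts its average age at about 8.94 h.

A lot of one age keeps the share exp(−k × age), with k = 0.0610 h⁻¹ for the step from target to over-reaction product, and I treat each flask as one lot of its average age. I therefore commit to about 73.7% for south-east and 58.0% for west. A tank ages target for its residence time on average, 30.0 h in east and 10 h in south-west, longer than the south-east age. My pick is south-east.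

The forecast also picks south-east, with higher figures than mine for south-east and west:

| Set-up | Forecast share of target |
|---|---|
| south-east | 76.1% |
| east | 35.3% |
| west | 59.8% |
| south-west | 62.1% |

Its ground for the winner is that “the dosed flask makes target right up to the end”.

The flask gives 76.0% for south-east, 35.3% for east, 59.8% for west and 62.1% for south-west, so south-east leads. The feed in south-east asks 21.2% of the enzyme's top rate, and substrate in that flask peaks at 0.00917 M. Now put the same charge into the south-east flask over 1.00 h, which is shorter than the clearing time. The crossing is passed: the feed runs at 0.150 M h⁻¹, above the top rate. That flask gives 60.8%, against 59.8% in west.

(Its constants belong to no real substance, and the outcome is calculated.)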